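In alder the open intermediate cannot wait for the partner: half of the partner takes 12.0 min to turn into second intermediate, but the open intermediate has a half-life by decomposition of 2.46 min, shorter than that. Starting material opens reversibly to open intermediate, and open intermediate and second intermediate join to target. Second intermediate also pairs to homo product, and open intermediate also decomposes.

all flasks: starting material 0.10 M; partner 0.120 M; time 15 min

| flask | temperature |
|---|---|
| alder | 50 °C |
| ash | 25 °C |
| larch | 100 °C |
| birch | 75 °C |

1. the best flask by amount of target, in percent of the starting material charged; "all alike" if 1.5 percentage points covers them all (alder / ash / larch / birch / all alike)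
2. amount of target at the end, in percent of the starting material charged, alder
3. amount of target at the end, in percent of the starting material charged, ash
4. amount of target at the end, in percent of the starting material charged, larch
5. amount of target at the end, in percent of the starting material charged, birch

- where a step has two of a species, its rate is k times that concentration squared, and two are used at each turn
- the constants hold at 50 °C; other temperatures follow from the activation energies and enthalpies

    starting material ⇌ open intermediate (K1 = 1.4, k1 = 0.026 s⁻¹, Ea1 = 76.0 kJ mol⁻¹, ΔH1 = −42.0 kJ mol⁻¹)
    partner → second intermediate (k2 = 9.6 × 10⁻⁴ s⁻¹, Ea2 = 106 kJ mol⁻¹)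
    open intermediate + second intermediate → target (k3 = 0.18 M⁻¹ s⁻¹, Ea3 = 55.0 kJ mol⁻¹)
    2 second intermediate → homo product (k4 = 0.33 M⁻¹ s⁻¹, Ea4 = 58.0 kJ mol⁻¹)
    open intermediate → decomposed reagent (k5 = 0.0047 s⁻¹, Ea5 = 94.0 kJ mol⁻¹)
    (constants at 50 °C)

Reckon alder, where the constants stand as given. Start with the opening. Forward and back together relax with a half-life of 15.6 s, shorter than the decomposition half-life, so take it as an equilibrium:

[open intermediate] = 0.10 M × 1.4 / (1 + 1.4) = 0.0583 M

Now balance the second intermediate, with the partner held at its charge. Set its supply equal to its two losses, the quasi-steady state:

9.6 × 10⁻⁴ s⁻¹ × 0.120 M = 2 × 0.33 M⁻¹ s⁻¹ × [second intermediate] squared + 0.18 M⁻¹ s⁻¹ × 0.0583 M × [second intermediate]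

[second intermediate] = 0.00747 M

Check the assumption: at this level it settles in about 49.1 s, shorter than the decomposition half-life.

Next compare the two exits of the open intermediate. Both are first order in it, so [open intermediate] cancels:

0.18 M⁻¹ s⁻¹ × 0.00747 M / 0.0047 s⁻¹ = 0.286

This number, target made per decomposed reagent made at a given moment, is the capture ratio, a selectivity factor. Turn it into a share of what leaves:

0.286 / (1 + 0.286) = 22.2 %

With the ratio held at this value and the open intermediate leaving by these two exits, my estimate for alder is 22.2 % of the charge. Stop there by hand; the other flasks need their constants moved by temperature.

The forecast names alder as best. It gives 22 % for alder (range 20 % to 24 %), 2 % for ash, 8.6 % for larch and 18 % for birch. Its ground for alder: “activation and decomposition are balanced”. Its route was a coarse integration of the target rate, and mine is a share.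

The simulation gives alder as best, with 20.8 % in alder, 1.92 % in ash, 8.87 % in larch and 15.9 % in birch.

Put alder's [second intermediate], 0.00842 M at 15.0 min, in place of the reckoned level, and the capture ratio at that moment moves from 0.286 to 0.323, while the amounts gathered by then, target to decomposed reagent, stand in alder at 0.281. In ash at 15.0 min, decomposition uses open intermediate 4.7 times faster than capture does, a capture ratio of 0.213, with target at 1.92 %, decomposed reagent at 11.1 % and open intermediate still at 65.8 %; left for 150 min, ash holds 20.5 % target.

(The constants used here were chosen freely, and the outcome is calculated.)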